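The earlier runs and the new flask are simulated for an exercise, and the scatter is random.

The easy step was to take the added product off Thursday's readings: at 42 min Thursday's flask had made 0.233 M and Saturday's flask 0.235 M.

in all of them: free catalyst 0.0480 M

| flask | substrate | reagent | product | time |
|---|---|---|---|---|
| Saturday's | 0.600 M | 0.480 M |  |  |
| Tuesday's | 0.360 M | 0.240 M |  |  |
| Thursday's | 0.600 M | 0.480 M | 0.180 M |  |
| Monday's | 0.600 M | 0.480 M |  | 170 min |

| run | time / min | [product] / M |
|---|---|---|
| Saturday's run | 7.0 | 0.117 |
| Saturday's run | 14 | 0.173 |
| Saturday's run | 21 | 0.208 |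
| Saturday's run | 28 | 0.217 |
| Saturday's run | 35 | 0.228 |
| Saturday's run | 42 | 0.235 |
| Tuesday's run | 7.0 | 0.058 |
| Tuesday's run | 14 | 0.083 |
| Tuesday's run | 21 | 0.098 |
| Tuesday's run | 28 | 0.109 |
| Tuesday's run | 35 | 0.109 |
| Tuesday's run | 42 | 0.113 |
| Thursday's run | 7.0 | 0.300 |
| Thursday's run | 14 | 0.350 |
| Thursday's run | 21 | 0.385 |
| Thursday's run | 28 | 0.397 |
| Thursday's run | 35 | 0.407 |
| Thursday's run | 42 | 0.413 |

(each reading ± 0.003 M)

1. product in the Monday's run at 170 min, as a share of the substrate charged

- Overall: substrate + reagent -> product, with free catalyst as catalyst.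
- Constant volume, constant temperature.
- Readings of a species count what is bound in complexes too.

I went through the settings one at a time. By hand, added product would slow a flask that it inhibited, but those two amounts differ by 0.00200 M, with a scatter of 0.003 M on each reading, so I set that setting aside.

The reagent came next. It is the limiting reagent, so Saturday's charge allows 80.0 % of the substrate. Yet Saturday's flask read 0.235 M at 42 min, 39.2 % of its substrate, and had gained 0.00700 M over the last 7.00 min. I therefore reckoned from the reagent left:

ln(c(reagent, charged) / c(reagent, left)) = ln(0.480 M / 0.245 M) = 0.673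

I carried this as the reach, the logarithm of reagent charged over reagent left.

Then I lowered the charges. With the same free catalyst and the same reach, Tuesday's flask should make

0.240 M × (1 − exp(−0.673)) = 0.118 M

and its last reading was 0.113 M.

The last setting is time. Monday's flask repeats Saturday's charge and runs to 170 min, so the same reach gives

80.0 % × (1 − exp(−0.673)) = 39.2 %

I took that as my estimate, and a low one, since Saturday's readings were still rising. The forecast, judging “far short of completion, so the catalyst is dying”, stood higher than my estimate at 40.5 %.

Monday's flask gave 39.9 %.

    free catalyst + reagent ⇌ catalyst-reagent complex, settled at all times (8.200 M⁻¹)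
    catalyst-reagent complex + substrate → product + free catalyst (2.724 M⁻¹ min⁻¹)
    free catalyst + substrate → spent catalyst + substrate (0.6300 M⁻¹ min⁻¹)
    free catalyst + impurity → spent catalyst

Monday's reach came to 0.692. Without the conversion of free catalyst by substrate into spent catalyst, Monday's flask gives 80.0 %, the reagent ceiling, so that conversion is what stopped it. Turnover and that conversion each carry one substrate, which cancels, and the catalyst left past the impurity gives a limiting reach of 2.72 M⁻¹ min⁻¹ × 8.20 M⁻¹ / 0.630 M⁻¹ min⁻¹ × (0.0480 M − 0.0281 M) = 0.705. With the full catalyst charge that reach becomes 1.70, which gives 65.4 %, and Monday's flask without the impurity stands at 63.9 %.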